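**Plan**

Locants, used throughout for the six carbons that become the ring: C1 quaternary C(CH3)(O-aroyl), C2 ring C=O, C3 =C(CH3), C4 =C(chain), C5 CH2, C6 CHOH. The SMILES reads (1R,6S), with O1 and O6 trans.
Cuts, in retrosynthetic order: the two phenol benzyl ethers; the chain C=O (back to a pent-1-ynyl group on C4); a CO2 unit returned to C3 and tied to O6 as a lactone, with the alkene moved to C4=C5; the aroyl–O1 bond; last, C2–C3 and C6–C1 together.
Enabling feature: C3 and C6 stand 1,4 across the cyclohexenone, C6 bears oxygen and C3 is alpha to the C2 ketone, so an O6–C(=O)–C3 bridge is a beta-keto lactone that later leaves as CO2 without trace. With that bridge, C3–C4–C5–C6 plus O–C=O is the flat ring of a 2-pyrone, and C1(CH3)(O)–C2(=O) is lactic acid at its ketene acetal level.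
Forward: the pyrone ring is made first and its chain is added by Sonogashira coupling. One dearomatising [4+2] cycloaddition closes ring C1–C6. Then follow unmasking of C2=O, aroylation of O1 while O6 is still the lactone, lactone opening with decarboxylation, alkyne hydration and debenzylation.
Stereochemistry: (S)-lactic acid is the only chiral source. Its centre is parked in a tert-butyl acetal, which returns it to C1 (attack anti to tert-butyl). The endo rule relays it to C6, and all other new centres are temporary and are erased.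

Key step: step 6

Remark: 2-methylmalonyl dichloride and methyl orsellinate are taken as catalogue chemicals.

**Route**

Step 1
Reactants: 1 (S)-lactic acid; 2 pivalaldehyde
Product: 3 (2S,5S)-2-tert-butyl-5-methyl-1,3-dioxolan-4-one (cis)
Conditions: TsOH·H2O (cat.), H2SO4 (cat.), pentane, reflux, Dean–Stark; crystallisation from pentane/Et2O, −78 °C
Reagents that add atoms: none
Why: Acid-catalysed acetalisation with azeotropic water removal follows the self-regeneration-of-stereocentres principle, in which the lactic acid centre (C5 of the dioxolanone) should direct the new acetal centre C2 to the cis (2S,5S) isomer, and crystallisation removes the minor trans isomer.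

Step 2
Reactants: 3 (2S,5S)-2-tert-butyl-5-methyl-1,3-dioxolan-4-one
Product: 4 (2S)-2-tert-butyl-4-(tert-butyldimethylsilyloxy)-5-methyl-1,3-dioxole
Conditions: LDA, THF, −78 °C; TBSCl, DMPU, −78→−30 °C
Reagents that add atoms: tert-butyldimethylsilyl chloride, CC(C)(C)[Si](C)(C)Cl
Why: Kinetic enolisation and O-silylation of a lactone enolate (silyl ketene acetal formation) should flatten the former lactic acid centre, while the untouched acetal centre C2 keeps the chiral information.

Step 3
Reactants: 5 2-methylmalonyl dichloride; 6 ethyl vinyl ether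
Product: 7 4-hydroxy-3-methyl-2H-pyran-2-one
Conditions: Et2O, −10→35 °C
Reagents that add atoms: none
Why: C-acylation of the enol ether by one acid chloride, loss of HCl, and closure of the ether oxygen onto the second acid chloride with loss of chloroethane is the known malonyl dichloride/enol ether route to 6-unsubstituted 4-hydroxy-2-pyrones.

Step 4
Reactants: 7 4-hydroxy-3-methyl-2H-pyran-2-one
Product: 8 3-methyl-2-oxo-2H-pyran-4-yl trifluoromethanesulfonate
Conditions: Tf2O, Et3N, CH2Cl2, −78→0 °C
Reagents that add atoms: trifluoromethanesulfonic anhydride, O=S(=O)(OS(=O)(=O)C(F)(F)F)C(F)(F)F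
Why: O-sulfonylation of the vinylogous acid is routine for 4-hydroxy-2-pyrones and turns C4 into a cross-coupling site.

Step 5
Reactants: 8 3-methyl-2-oxo-2H-pyran-4-yl trifluoromethanesulfonate; 9 1-pentyne
Product: 10 3-methyl-4-(pent-1-yn-1-yl)-2H-pyran-2-one
Conditions: PdCl2(PPh3)2 (3 mol %), CuI (5 mol %), Et3N, THF, 25 °C
Reagents that add atoms: none
Why: Sonogashira coupling of 4-sulfonyloxy- and 4-halo-2-pyrones with terminal alkynes is well known, because the electron-poor C4–O bond adds readily to zerovalent palladium, and it brings in the whole chain as a masked 2-oxopentyl group.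

Step 6
Reactants: 4 (2S)-2-tert-butyl-4-(tert-butyldimethylsilyloxy)-5-methyl-1,3-dioxole; 10 3-methyl-4-(pent-1-yn-1-yl)-2H-pyran-2-one
Product: 11 endo cycloadduct, (1S,4R,7R,8R)-8-(tert-butyldimethylsilyloxy)-4,7-dimethyl-5-(pent-1-yn-1-yl)-2-oxabicyclo[2.2.2]oct-5-en-3-one whose O7 and O8 (both endo, syn to C5=C6) are joined in an (S)-2,2-dimethylpropylidene acetal, tert-butyl cis to the C7 methyl on the dioxolane
Conditions: 4 (2 equiv), CH2Cl2, 13 kbar, 25 °C, 72 h
Reagents that add atoms: none
Why: The trioxygenated, very electron-rich C4=C5 bond of 4 (high HOMO) and the electron-poor diene C3=C4–C5=C6 of pyrone 10 (LUMO lowered by the lactone carbonyl and the conjugated alkyne) should combine in a concerted but asynchronous inverse-electron-demand Diels–Alder reaction, with the C6–C1 bond running ahead of the C2–C3 bond. The closest known reaction type is the cycloaddition of 2-pyrones with ketene acetals, vinyl ethers and 1,3-dioxoles, which under pressure at ambient temperature stops at the CO2-bridged 2-oxabicyclo[2.2.2]oct-5-en-3-one. The carbocycle C1–C6 is closed in this suprafacial [4+2] mode, which at the same time creates the bridged lactone and the cis-fused dioxolane. C1 is controlled by the acetal centre of 4, since the pyrone can reach the flat dioxole only on the face anti to tert-butyl (C6 takes the place of the former lactic acid hydrogen, giving 1R), and C6 is controlled by the endo rule, the tied-back dioxole ring lying under C4–C5 of the diene while CH3 and the bulky OTBS point outward, so that O1 ends anti to the O6 bridge (trans, 6S). Regioselectivity follows from polarity, the nucleophilic methyl-bearing carbon of the ketene acetal bonding to the unsubstituted pyrone C6 (largest LUMO coefficient) and the acetal carbon to C3. Retention of the CO2 bridge is secured by using pressure instead of heat, and the slim linear alkynyl group keeps the endo pocket open and offers no carbonyl for a competing Mukaiyama addition.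

Step 7
Reactants: 11 endo cycloadduct
Product: 12 (1S,4R,7R)-7-hydroxy-4,7-dimethyl-5-(pent-1-yn-1-yl)-2-oxabicyclo[2.2.2]oct-5-ene-3,8-dione
Conditions: TBAF, AcOH, THF, 0 °C
Reagents that add atoms: none
Why: Fluoride cleaves the Si–O bond of the mixed silyl ketal, the hemiketal oxide collapses to the C2 ketone by expelling the acetal oxygen (the better leaving group, as in the forward Claisen breakdown), and the hemiacetal sheds pivalaldehyde, with acetic acid buffering the beta-keto lactone and neither C1 nor C6 touched.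

Step 8
Reactants: 13 methyl orsellinate (methyl 2,4-dihydroxy-6-methylbenzoate)
Product: 14 methyl 2,4-bis(benzyloxy)-6-methylbenzoate
Conditions: BnBr, K2CO3, DMF, 60 °C
Reagents that add atoms: benzyl bromide, BrCc1ccccc1
Why: Williamson etherification of both phenols is standard for orsellinates, and mild heating also alkylates the hydrogen-bonded ortho phenol.

Step 9
Reactants: 14 methyl 2,4-bis(benzyloxy)-6-methylbenzoate
Product: 15 2,4-bis(benzyloxy)-6-methylbenzoic acid
Conditions: KOH, DMSO/H2O, 100 °C; then 1 M HCl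
Reagents that add atoms: potassium hydroxide, [K+].[OH-]
Why: Saponification of a doubly ortho-substituted methyl benzoate needs forcing hydroxide conditions, which benzyl ethers tolerate.

Step 10
Reactants: 15 2,4-bis(benzyloxy)-6-methylbenzoic acid
Product: 16 2,4-bis(benzyloxy)-6-methylbenzoyl chloride
Conditions: (COCl)2, DMF (cat.), CH2Cl2, 0→25 °C
Reagents that add atoms: oxalyl chloride, ClC(=O)C(=O)Cl
Why: Chlorination through the Vilsmeier-type chloroiminium species is the standard mild conversion of an electron-rich benzoic acid into its chloride, and benzyl ethers are inert to it.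

Step 11
Reactants: 12 (1S,4R,7R)-7-hydroxy-4,7-dimethyl-5-(pent-1-yn-1-yl)-2-oxabicyclo[2.2.2]oct-5-ene-3,8-dione; 16 2,4-bis(benzyloxy)-6-methylbenzoyl chloride
Product: 18 (1S,4R,7R)-4,7-dimethyl-3,8-dioxo-5-(pent-1-yn-1-yl)-2-oxabicyclo[2.2.2]oct-5-en-7-yl 2,4-bis(benzyloxy)-6-methylbenzoate, via aroyl triflate 17 (not isolated)
Conditions: 16, AgOTf, CH2Cl2, −78 °C; then 12, 2,6-di-tert-butyl-4-methylpyridine, −78→0 °C
Reagents that add atoms: silver trifluoromethanesulfonate, [Ag+].[O-]S(=O)(=O)C(F)(F)F (its triflate stays only in intermediate 17)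
Why: Chloride abstraction gives an aroyl triflate that reacts as a linear, dialkoxy-stabilised acylium ion, the known way to acylate hindered tertiary alcohols with doubly ortho-substituted benzoyl groups at low temperature, and O6 is still locked in the lactone so only O1 can react and the C1–O bond (hence 1R) is not broken.

Step 12
Reactants: 18 (1S,4R,7R)-4,7-dimethyl-3,8-dioxo-5-(pent-1-yn-1-yl)-2-oxabicyclo[2.2.2]oct-5-en-7-yl 2,4-bis(benzyloxy)-6-methylbenzoate
Product: 20 (1R,6S)-6-hydroxy-1,3-dimethyl-2-oxo-4-(pent-1-yn-1-yl)cyclohex-3-en-1-yl 2,4-bis(benzyloxy)-6-methylbenzoate, via beta-keto acid 19 (not isolated)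
Conditions: LiOH, THF/H2O, 0 °C; then 1 M HCl to pH 2, 40 °C
Reagents that add atoms: lithium hydroxide, [Li+].[OH-] (its oxygen stays only in intermediate 19 and leaves with CO2)
Why: In this saponification–decarboxylation, hydroxide should open the strained bridged lactone at its acyl carbon (C6–O intact, 6S kept) while the hindered benzoate of a tertiary alcohol is inert, and on acidification the beta-keto acid loses CO2 through the six-centre transition state and the dienol is drained under acid equilibration by protonation at C5 to the conjugated tetrasubstituted C3=C4 enone.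

Step 13
Reactants: 20 (1R,6S)-6-hydroxy-1,3-dimethyl-2-oxo-4-(pent-1-yn-1-yl)cyclohex-3-en-1-yl 2,4-bis(benzyloxy)-6-methylbenzoate
Product: 21 (1R,6S)-6-hydroxy-1,3-dimethyl-2-oxo-4-(2-oxopentyl)cyclohex-3-en-1-yl 2,4-bis(benzyloxy)-6-methylbenzoate
Conditions: (Ph3P)AuNTf2 (5 mol %), 1,4-dioxane/H2O 10:1, 50 °C
Reagents that add atoms: water, O
Why: In this alkyne hydration catalysed by monovalent gold, the enone polarises the triple bond so that water attacks the distal, propyl-bearing carbon (formal 1,6-addition), which gives only the 2-oxopentyl ketone, and the ring carbonyl is trans to the alkyne across C3=C4 and cannot cyclise onto it.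

Step 14
Reactants: 21 (1R,6S)-6-hydroxy-1,3-dimethyl-2-oxo-4-(2-oxopentyl)cyclohex-3-en-1-yl 2,4-bis(benzyloxy)-6-methylbenzoate
Product: 22 talarophilone, (1R,6S)-6-hydroxy-1,3-dimethyl-2-oxo-4-(2-oxopentyl)cyclohex-3-en-1-yl 2,4-dihydroxy-6-methylbenzoate
Conditions: H2 (1 atm), Pd/C (10 wt %), EtOAc, 25 °C
Reagents that add atoms: none
Why: Hydrogenolysis of aryl benzyl ethers is fast and neutral, whereas the tetrasubstituted enone, both ketones, the homoallylic alcohol and the hindered ester should be left unchanged.

**Compound list**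

1 | (S)-lactic acid | C[C@H](O)C(=O)O | starting material
2 | pivalaldehyde | CC(C)(C)C=O | starting material
3 | (2S,5S)-2-tert-butyl-5-methyl-1,3-dioxolan-4-one | C[C@@H]1O[C@H](C(C)(C)C)OC1=O | intermediate
4 | (2S)-2-tert-butyl-4-(tert-butyldimethylsilyloxy)-5-methyl-1,3-dioxole | CC1=C(O[Si](C)(C)C(C)(C)C)O[C@@H](C(C)(C)C)O1 | intermediate
5 | 2-methylmalonyl dichloride | CC(C(=O)Cl)C(=O)Cl | starting material
6 | ethyl vinyl ether | C=COCC | starting material
7 | 4-hydroxy-3-methyl-2H-pyran-2-one | CC1=C(O)C=COC1=O | intermediate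
8 | 3-methyl-2-oxo-2H-pyran-4-yl trifluoromethanesulfonate | CC1=C(OS(=O)(=O)C(F)(F)F)C=COC1=O | intermediate
9 | 1-pentyne | CCCC#C | starting material
10 | 3-methyl-4-(pent-1-yn-1-yl)-2H-pyran-2-one | CCCC#CC1=C(C)C(=O)OC=C1 | intermediate
11 | endo cycloadduct (CO2-bridged, dioxolane-fused silyl ketal) | CCCC#CC1=C[C@@H]2OC(=O)[C@@]1(C)[C@]3(O[Si](C)(C)C(C)(C)C)O[C@@H](C(C)(C)C)O[C@]23C | intermediate
12 | (1S,4R,7R)-7-hydroxy-4,7-dimethyl-5-(pent-1-yn-1-yl)-2-oxabicyclo[2.2.2]oct-5-ene-3,8-dione | CCCC#CC1=C[C@@H]2OC(=O)[C@@]1(C)C(=O)[C@]2(C)O | intermediate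
13 | methyl orsellinate | COC(=O)c1c(C)cc(O)cc1O | starting material
14 | methyl 2,4-bis(benzyloxy)-6-methylbenzoate | COC(=O)c1c(C)cc(OCc2ccccc2)cc1OCc3ccccc3 | intermediate
15 | 2,4-bis(benzyloxy)-6-methylbenzoic acid | OC(=O)c1c(C)cc(OCc2ccccc2)cc1OCc3ccccc3 | intermediate
16 | 2,4-bis(benzyloxy)-6-methylbenzoyl chloride | ClC(=O)c1c(C)cc(OCc2ccccc2)cc1OCc3ccccc3 | intermediate
17 | 2,4-bis(benzyloxy)-6-methylbenzoyl trifluoromethanesulfonate | O=C(OS(=O)(=O)C(F)(F)F)c1c(C)cc(OCc2ccccc2)cc1OCc3ccccc3 | intermediate
18 | (1S,4R,7R)-4,7-dimethyl-3,8-dioxo-5-(pent-1-yn-1-yl)-2-oxabicyclo[2.2.2]oct-5-en-7-yl 2,4-bis(benzyloxy)-6-methylbenzoate | CCCC#CC1=C[C@@H]2OC(=O)[C@@]1(C)C(=O)[C@]2(C)OC(=O)c3c(C)cc(OCc4ccccc4)cc3OCc5ccccc5 | intermediate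
19 | (1R,4S,5R)-5-{[2,4-bis(benzyloxy)-6-methylbenzoyl]oxy}-4-hydroxy-1,5-dimethyl-6-oxo-2-(pent-1-yn-1-yl)cyclohex-2-ene-1-carboxylic acid | CCCC#CC1=C[C@H](O)[C@@](C)(OC(=O)c2c(C)cc(OCc3ccccc3)cc2OCc4ccccc4)C(=O)[C@]1(C)C(=O)O | intermediate
20 | (1R,6S)-6-hydroxy-1,3-dimethyl-2-oxo-4-(pent-1-yn-1-yl)cyclohex-3-en-1-yl 2,4-bis(benzyloxy)-6-methylbenzoate | CCCC#CC1=C(C)C(=O)[C@](C)(OC(=O)c2c(C)cc(OCc3ccccc3)cc2OCc4ccccc4)[C@@H](O)C1 | intermediate
21 | (1R,6S)-6-hydroxy-1,3-dimethyl-2-oxo-4-(2-oxopentyl)cyclohex-3-en-1-yl 2,4-bis(benzyloxy)-6-methylbenzoate | CCCC(=O)CC1=C(C)C(=O)[C@](C)(OC(=O)c2c(C)cc(OCc3ccccc3)cc2OCc4ccccc4)[C@@H](O)C1 | intermediate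
22 | talarophilone | CCCC(=O)CC1=C(C)C(=O)[C@](C)(OC(=O)c2c(C)cc(O)cc2O)[C@@H](O)C1 | target

**Step count**

Total step count: 14.
Longest linear sequence: 9 (steps 3, 4, 5, 6, 7, 11, 12, 13, 14).

**Steps most likely to fail**

1. **Step 6.**
   - What may go wrong: the cycloaddition between a tetrasubstituted dienophile and a 3,4-disubstituted pyrone may be too slow, the bridged adduct may lose CO2, or the approach may leak to exo.
   - The fallback sets out from 4 and 10 and comes back at 20. It gives up the bridge on purpose and re-installs O6 by substrate control.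
   - Heating 4 and 10 in toluene at 130 °C (sealed tube) should let the adduct extrude CO2 and give the cyclohexadiene ketal F1. C1 is still set by attack anti to tert-butyl, and endo or exo approach no longer matters.
   - TBAF/AcOH should unmask the ortho-quinol F2.
   - Aroylation with 16/AgOTf on this flatter tertiary alcohol should give the ortho-quinol ester F3.
   - mCPBA in CH2Cl2 should epoxidise the distal, more electron-rich C5=C6 bond anti to the aroyloxy group and give the epoxide F4.
   - Hydrogenolysis of the alkenyl oxirane with HCO2H/Et3N, Pd2(dba)3·CHCl3 and Bu3P in 1,4-dioxane delivers hydride to C5 through the allyl complex of divalent palladium. It leaves the C6–O bond intact and gives 20.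

2. **Step 11.**
   - What may go wrong: the crowded endo tertiary hydroxyl may fail to capture the acylium ion, or acid may trigger an alpha-ketol shift of the bicyclic ketol.
   - The fallback sets out from 12 and comes back at 20. It changes from cationic acylation on the bicycle to anionic acylation on the monocycle.
   - LiOH in THF/H2O followed by 1 M HCl should open and decarboxylate 12 to the diol F5.
   - TESCl/imidazole should silylate only the secondary hydroxyl and give the silyl ether F6.
   - LiHMDS at −78 °C followed by 16 should acylate the lithium alkoxide and give the silylated ester F7. A strong base is now tolerable because the beta-keto lactone is gone and the silyl group on O6 blocks the retro-aldol path.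
   - HF·pyridine in THF then gives 20.

3. **Step 12.**
   - What may go wrong: retro-aldol or retro-Claisen ring cleavage, and migration of the aroyl group to O6, may occur under hydroxide.
   - The fallback sets out from 18 and comes back at 20 without any hydroxide.
   - Neutral alcoholysis of the strained lactone with allyl alcohol, catalysed by (ClBu2Sn)2O in toluene at 40 °C, should give the allyl beta-keto ester F8.
   - Pd(PPh3)4 and morpholine in THF at 25 °C remove the allyl group. The liberated beta-keto acid loses CO2 and the dienol is protonated to 20.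

**Further compounds**

F1 | step 6 | cyclohexadiene ketal (TBS ketal and (S)-2,2-dimethylpropylidene acetal of the ortho-quinol, CO2 lost) | CCCC#CC1=C(C)[C@]2(O[Si](C)(C)C(C)(C)C)O[C@@H](C(C)(C)C)O[C@]2(C)C=C1
F2 | step 6 | (6R)-6-hydroxy-2,6-dimethyl-3-(pent-1-yn-1-yl)cyclohexa-2,4-dien-1-one | CCCC#CC1=C(C)C(=O)[C@](C)(O)C=C1
F3 | step 6 | (1R)-1,3-dimethyl-2-oxo-4-(pent-1-yn-1-yl)cyclohexa-3,5-dien-1-yl 2,4-bis(benzyloxy)-6-methylbenzoate | CCCC#CC1=C(C)C(=O)[C@](C)(OC(=O)c2c(C)cc(OCc3ccccc3)cc2OCc4ccccc4)C=C1
F4 | step 6 | (1R,5S,6S)-5,6-epoxy-1,3-dimethyl-2-oxo-4-(pent-1-yn-1-yl)cyclohex-3-en-1-yl 2,4-bis(benzyloxy)-6-methylbenzoate | CCCC#CC1=C(C)C(=O)[C@](C)(OC(=O)c2c(C)cc(OCc3ccccc3)cc2OCc4ccccc4)[C@H]5O[C@@H]15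
F5 | step 11 | (5S,6R)-5,6-dihydroxy-2,6-dimethyl-3-(pent-1-yn-1-yl)cyclohex-2-en-1-one | CCCC#CC1=C(C)C(=O)[C@](C)(O)[C@@H](O)C1
F6 | step 11 | (5S,6R)-6-hydroxy-2,6-dimethyl-3-(pent-1-yn-1-yl)-5-(triethylsilyloxy)cyclohex-2-en-1-one | CCCC#CC1=C(C)C(=O)[C@](C)(O)[C@@H](O[Si](CC)(CC)CC)C1
F7 | step 11 | (1R,6S)-1,3-dimethyl-2-oxo-4-(pent-1-yn-1-yl)-6-(triethylsilyloxy)cyclohex-3-en-1-yl 2,4-bis(benzyloxy)-6-methylbenzoate | CCCC#CC1=C(C)C(=O)[C@](C)(OC(=O)c2c(C)cc(OCc3ccccc3)cc2OCc4ccccc4)[C@@H](O[Si](CC)(CC)CC)C1
F8 | step 12 | allyl (1R,4S,5R)-5-{[2,4-bis(benzyloxy)-6-methylbenzoyl]oxy}-4-hydroxy-1,5-dimethyl-6-oxo-2-(pent-1-yn-1-yl)cyclohex-2-ene-1-carboxylate | CCCC#CC1=C[C@H](O)[C@@](C)(OC(=O)c2c(C)cc(OCc3ccccc3)cc2OCc4ccccc4)C(=O)[C@]1(C)C(=O)OCC=C
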